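Remark on the chemistry: ring positions follow the IUPAC numbering of (−)-quinic acid (C7 is the carboxyl carbon; O1, O3 and O4 lie on one ring face, O5 and C7 on the other). Read this way the SMILES is 3-O-caffeoyl-4-O-p-coumaroylquinic acid with both alkenes E, and that compound is planned for.

## The problem

The target is a single cyclohexane with four stereocentres: the quaternary carbinol C1, which carries the carboxyl carbon C7, and the three contiguous oxygenated carbons C3, C4 and C5. O3 and O4 are cis and carry two different E-hydroxycinnamoyl groups (caffeoyl on O3, p-coumaroyl on O4), whereas O1, O5 and the acid are free, so O3 and O4 must be told apart while O5 stays untouched. No ring fusion has to be made; the carbon problem is the six-membered ring and the quaternary centre, whose carboxyl must end cis to O5 and trans to O3 and O4. The C3–C5 triad (cis, then trans) is the arabino pattern and can be taken from a pentose. C1, however, stands 1,3 to both C3 and C5 with a methylene between, so these centres can steer it only through the ring conformation or through a tether. The fragile groups are the two cinnamates (base cleaves them or moves them to a neighbouring hydroxyl, above all from O4 to O5), the catechol, and any intermediate C1 ketone flanked by C3–O and C5–O, which loses an oxygen by E1cB under base. The enabling feature is the 1,3-cis relation of C7 and O5 across C6: a one-carbon nucleophile tied to O5 through silicon can reach C1 only on that face, closing the six-membered ring C7–Si–O5–C5–C6–C1. The same relation later lets C7 and O5 be locked as the γ-lactone (6-oxabicyclo[3.2.1]octane), which hides O5 and the acid while O3 and O4 are acylated.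

## Retrosynthesis

Target 28 is traced back to the lactone 27, in which O5 and C7 are joined and the three phenols are acetates. One acidic hydrolysis should undo both. An acidic last step is preferred to any basic one because acyl shift from O4 to the freed O5 is base-promoted. The precursor is simpler in that O5 and the acid are one function and no free catechol is carried.

Lactone 27 is cut at the two ester C–O bonds, first to mono-ester 24 and acid chloride 26, then to 1,5-quinide 21 and acid chloride 23 (the chlorides come from the commercial acetylated acids 25 and 22). Acylating the lactone is preferred to acylating an open quinate because O5 cannot compete. In the lactone chair O3 is equatorial, O4 axial beside the bridge and O1 tertiary, so the order O3 first, O4 second follows the intrinsic reactivity. The forward reactions must be run under non-equilibrating conditions so that the first ester stays on O3.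

Quinide 21 comes from its 3,4-acetonide 20, and 20 from triol 18 by oxidation of the C7 hydroxymethyl group with capture by O5. This cut is chosen because the key step delivers C7 at the alcohol level. Lactonisation is possible only for the C1 epimer with C7 cis to O5, so the step also proves the configuration. The forward oxidation must stop short of cleaving the C1–C7 glycol.

Triol 18 is the Tamao oxidation product of the cyclic alkoxysilane 17: the C7–Si bond becomes C7–OH and the Si–O5 bond is hydrolysed. Silicon is preferred to a carbon-based tether because it can be excised completely, leaving only the hydroxymethyl group. The forward reaction must tolerate a β-hydroxysilane without Peterson elimination, which mild fluoride/bicarbonate conditions do.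

Oxasilinane 17 is cut at C1–C7, leading to ketone 15 with a bromomethyl(dimethyl)silyl group on O5. Against the neighbouring option, intermolecular addition of a one-carbon nucleophile to the ketone, the tether replaces a conformational preference by a geometric necessity. The precursor has one ring and one stereocentre fewer. The forward reaction needs a carbanion generated without base, because the ketone is β-oxygenated on both sides; samarium diiodide is chosen for that reason.

Ketone 15 is the silyl ether of hydroxy ketone 13 with chlorosilane 14; 13 comes from the silyl-protected ketone 12, and 12 from dithioketal 11. These are changes of protecting and functional groups only. The tether is put on last because a bromomethylsilyl ether would not survive the organolithium chemistry that builds the ring. Each forward step must stay near neutral, since the β-alkoxy ketone eliminates under base.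

Dithioketal 11 is cut at C1–C2 and C1–C6: 1,3-dithiane 8 as the C1 unit is alkylated twice by the bis-triflate 7 of a protected arabinitol. Both new bonds go to an achiral carbon, so no stereocentre is made in the ring-forming step and the pentitol carries all three. An aldol or metathesis ring closure would have to create or protect one of them.

Bis-triflate 7 comes from diol 6, and 6 from D-arabinose 1 through benzyl glycoside 2, acetonide 3 and silyl ether 4. Sugar C2, C3 and C4 become ring C5, C4 and C3; sugar C1 and C5 become C6 and C2. The pyranoside is used because it exposes the one cis-diol (O3/O4 of the sugar) for the acetonide and leaves O2 alone. O2 must be capped before C5 is activated, since a free O2 sits 1,4 to C5 on a cis-dioxolane and would close a tetrahydrofuran.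

## Roads not taken

Alternative 1: the ring is cut at C4–C5 as an aldol. Desymmetrised citric acid supplies C1 with its hydroxyl and carboxyl (as an isopropylidene dioxolanone) and both methylene arms. One arm is grown into an acyloxymethyl ketone already carrying the allyl-protected coumaroyl group and the other is cut back to an aldehyde, giving keto aldehyde A2. A proline enamine of the C3 ketone, formed toward the acyloxy carbon, would add to the aldehyde and close the ring to the 3-dehydroquinate A1, setting C4 and C5 together.
- Merits: a cheap achiral start; no facial problem at C1, which is fixed when the arms are told apart; the carboxyl at its final oxidation level; the O4 ester in place before the ring exists. In the last two respects it is better than the chosen plan, which must oxidise C7 afterwards and must rely on an equatorial/axial rate difference to place the esters.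
- Weak points: the enamine must form toward C4 and not C2. The catalyst must match or override a quaternary centre 1,3 to both new centres. A1 is a β-hydroxy-α-acyloxy ketone, open to dehydration, C4 epimerisation and acyl shift. The C3 ketone must then be reduced to the axial alcohol and O3 acylated beside a free O5.
- Comparison: four selectivities in a row, none enforced by structure, stand against one in the chosen plan, where three stereocentres are bought and the fourth is fixed by a tether.

Alternative 2: the bond cut is C3–O3. The starting point is the cyclohex-3-ene silanol A4, which already holds C1 and C5 and carries O1 as a di-tert-butylsilanol, O5 as a 4-methoxybenzyl ether and the acid as a 2-(trimethylsilyl)ethyl ester. Treated with an iodonium source, the silanol oxygen of A4 would open the iodonium ion at C3 on the O1 face and close a 1,3-dioxa-2-silinane, giving the iodo silylene ether A3 with iodide at C4 anti to O3. Displacement of the iodide of A3 by a coumarate with inversion would bring O4 in cis to O3, already acylated.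
- Merits: O3 is delivered by a tether, with the same certainty as C7 in the chosen plan. Every oxygen of A3 emerges differentiated, so the mixed diester is regiochemically unambiguous, which is better than the chosen endgame. C7 needs no oxidation.
- Weak points: silanol A4 already contains the hard part, the relation of the quaternary C1 to C5, and no short de novo source for it is apparent. Displacement of the secondary ring iodide of A3, which lies between two oxygenated carbons, by a carboxylate competes with E2 and with neighbouring-group participation. The iodonium reagent must spare the electron-rich benzyl ether.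
- Comparison: this road has the better end, the chosen plan the better beginning. The chosen plan sets against it a defined chiral-pool origin for C3–C5 and a ring closure that creates no stereocentre.

Alternative 3: the cut is C1–C2, an aldol of the kind that makes 3-dehydroquinate in nature. Diketo ester A6 (methyl ketone at C3, the trans-4,5-diol as an acetonide, an α-keto ester at C1) would cyclise through the enol or an enamine of the methyl ketone onto the keto ester carbonyl, giving ethyl 4,5-O-isopropylidene-3-dehydroquinate A5.
- Merits: the shortest carbon assembly of the four; ring, quaternary centre and carboxyl at the right oxidation level in one step. In step count and oxidation-state economy it beats the chosen plan.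
- Weak points: the configuration at C1, the crux of the target, rests on the small preference of a reversible aldol. A6 has a methylene between the keto ester and C5–O and can lose O5 by E1cB. A5 dehydrates easily toward a dehydroshikimate. The C3 ketone must be reduced to the axial alcohol. After removal of the trans-acetonide, O4 and O5 (both equatorial) must be told apart for the coumaroyl group, which is harder than O3 versus O4 in a lactone.
- Comparison: the chosen plan spends extra steps (tether on, Tamao oxidation, oxidation of C7) to make the C1 configuration a matter of geometry and not of a ratio.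

Key step: step 10

## Route

Step 1
Reactants: 1 D-arabinose
Product: 2 benzyl β-D-arabinopyranoside
Conditions: BnOH (solvent), anhydrous HCl (cat.), 50 °C; crystallisation
Reagents that add atoms: benzyl alcohol, OCc1ccccc1
Why: Fischer glycosidation under thermodynamic control; the pyranoside with the axial benzyloxy group (β-D, anomeric effect) should predominate and crystallise, and no centre of the later ring is touched.

Step 2
Reactants: 2 benzyl β-D-arabinopyranoside
Product: 3 benzyl 3,4-O-isopropylidene-β-D-arabinopyranoside
Conditions: 2,2-dimethoxypropane, p-TsOH·H2O (cat.), acetone, rt; Et3N quench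
Reagents that add atoms: 2,2-dimethoxypropane, COC(C)(C)OC
Why: Acetal exchange (acetonide formation) takes the only cis-vicinal diol, O3/O4; O2, trans to O3, stays free.

Step 3
Reactants: 3 benzyl 3,4-O-isopropylidene-β-D-arabinopyranoside
Product: 4 benzyl 2-O-(tert-butyldimethylsilyl)-3,4-O-isopropylidene-β-D-arabinopyranoside
Conditions: TBSOTf, 2,6-lutidine, CH2Cl2, 0 °C
Reagents that add atoms: tert-butyldimethylsilyl triflate, CC(C)(C)[Si](C)(C)OS(=O)(=O)C(F)(F)F
Why: Silylation of the single free secondary hydroxyl; O2 (later O5 of the ring) must be capped before C5 is activated, or it would close onto C5 to a tetrahydrofuran.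

Step 4
Reactants: 4 benzyl 2-O-(tert-butyldimethylsilyl)-3,4-O-isopropylidene-β-D-arabinopyranoside
Product: 6 2-O-(tert-butyldimethylsilyl)-3,4-O-isopropylidene-D-arabinitol, via lactol 5 (not isolated)
Conditions: H2 (1 atm), Pd/C (10 wt%), EtOH, rt; filter; NaBH4, 0 °C
Reagents that add atoms: none
Why: Hydrogenolysis of the benzyl glycoside gives lactol 5, whose open aldehyde form is reduced by borohydride; cold, short reduction should limit silyl migration from O2 to O1, and the three stereocentres are untouched.

Step 5
Reactants: 6 2-O-(tert-butyldimethylsilyl)-3,4-O-isopropylidene-D-arabinitol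
Product: 7 2-O-(tert-butyldimethylsilyl)-3,4-O-isopropylidene-1,5-bis-O-(trifluoromethylsulfonyl)-D-arabinitol
Conditions: Tf2O, pyridine, CH2Cl2, −30 °C; cold aqueous work-up, used at once
Reagents that add atoms: triflic anhydride, O=S(=O)(OS(=O)(=O)C(F)(F)F)C(F)(F)F
Why: Sulfonylation of both primary alcohols; β-oxygenated primary triflates should be stable enough at low temperature to be carried on crude.

Step 6
Reactants: 7 2-O-(tert-butyldimethylsilyl)-3,4-O-isopropylidene-1,5-bis-O-(trifluoromethylsulfonyl)-D-arabinitol; 8 1,3-dithiane
Product: 11 5-O-(tert-butyldimethylsilyl)-3,4-O-isopropylidene-3,4,5-trihydroxycyclohexanone propane-1,3-diyl dithioketal, via 2-lithio-1,3-dithiane 9 (not isolated), via monoalkylated triflate 10 (not isolated)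
Conditions: 8, n-BuLi (1.05 equiv), THF, −30 °C; 7, THF, −78 °C; then t-BuLi (1.1 equiv), −78 → −40 °C
Reagents that add atoms: none
Why: Corey–Seebach alkylation twice at one dithiane carbon, a five-plus-one annulation known for pentitol bis-triflates: 9 displaces one triflate to give 10 (either end, both converge), the hindered base then deprotonates C2 of 10 and the anion closes the ring by 6-exo-tet displacement. No stereocentre forms (O3/O4 stay cis and O5 trans to O4, as in the pentitol), and the cis-dioxolane holds the chain ends together.

Step 7
Reactants: 11 5-O-(tert-butyldimethylsilyl)-3,4-O-isopropylidene-3,4,5-trihydroxycyclohexanone propane-1,3-diyl dithioketal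
Product: 12 5-O-(tert-butyldimethylsilyl)-3,4-O-isopropylidene-3,4,5-trihydroxycyclohexanone (the 5-O-silyl ether of 13)
Conditions: MeI, CaCO3, MeCN/H2O (4:1), 40 °C
Reagents that add atoms: water, O
Why: Dithioketal hydrolysis by S-methylation and attack of water under carbonate buffering; the near-neutral medium should spare the acetonide, the silyl ether and the β-oxygenated ketone.

Step 8
Reactants: 12 5-O-(tert-butyldimethylsilyl)-3,4-O-isopropylidene-3,4,5-trihydroxycyclohexanone
Product: 13 (3R,4S,5R)-5-hydroxy-3,4-(isopropylidenedioxy)cyclohexanone
Conditions: HF·pyridine, pyridine, THF, 0 °C → rt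
Reagents that add atoms: none
Why: Fluoride-mediated desilylation in a weakly acidic buffer, which avoids the E1cB loss of O3 or O5 that basic fluoride could cause and leaves the acetonide.

Step 9
Reactants: 13 (3R,4S,5R)-5-hydroxy-3,4-(isopropylidenedioxy)cyclohexanone; 14 (bromomethyl)chlorodimethylsilane
Product: 15 5-O-[(bromomethyl)dimethylsilyl]-3,4-O-isopropylidene-3,4,5-trihydroxycyclohexanone
Conditions: imidazole, CH2Cl2, 0 °C; rapid non-aqueous work-up, used directly
Reagents that add atoms: none
Why: O-silylation of the secondary alcohol with a chlorosilane under mild base, as in the preparation of bromomethylsilyl ethers for tethered cyclisations; the weak base should not enolise the ketone.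

Step 10
Reactants: 15 5-O-[(bromomethyl)dimethylsilyl]-3,4-O-isopropylidene-3,4,5-trihydroxycyclohexanone
Product: 17 7,8-O-isopropylidene-3,3-dimethyl-2-oxa-3-silabicyclo[3.3.1]nonane-5,7,8-triol (O5–SiMe2–C7H2 bridge from C5 to C1 on the face opposite O1 and O3 and O4), via alkylsamarium diiodide 16 (not isolated)
Conditions: SmI2 (2.5 equiv, 0.1 M in THF), HMPA (10 equiv), 0 °C, slow addition of 15 (final 0.01 M); sat. aq. NaHCO3
Reagents that add atoms: none
Why: Proposed new method: two single-electron transfers from SmI2 (divalent samarium), activated by HMPA, cleave the C–Br bond and give the silicon-stabilised alkylsamarium 16, which adds to the C1 carbonyl to form C1–C7 and a trivalent samarium alkoxide; the closest known reactions are SmI2 Barbier additions of alkyl and alkoxymethyl halides to ketones, additions of (alkoxydimethylsilyl)methyl Grignard reagents to ketones, and radical cyclisations of bromomethylsilyl ethers, none of which uses this carbanion on an oxygen tether. The ring closed is the 1,2-oxasilinane C7–Si–O5–C5–C6–C1, by 6-exo-trig attack. The new stereocentre C1 is set by the tether: the three-atom chain can span C5 and C1 only when both bonds are axial on the O5 face (chair with O5 and O4 axial), so C7 must enter cis to O5 and the hydroxyl is left cis to O3 and O4, as in quinic acid. The step needs the C–Br bond to be reduced before the ketone and addition to outrun enolisation; the first is expected from the easier reduction of an α-silyl bromide and the second from the low basicity and high oxophilicity of organosamarium reagents, so neither O3 nor O5 should be lost by E1cB. Peterson elimination of the β-silyl alkoxide is disfavoured because the new ring holds Si–C7 and C1–O1 anti and cannot bring them syn-periplanar. Slow addition at high dilution keeps intermolecular addition and pinacol coupling down.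

Step 11
Reactants: 17 7,8-O-isopropylidene-3,3-dimethyl-2-oxa-3-silabicyclo[3.3.1]nonane-5,7,8-triol
Product: 18 1-(hydroxymethyl)-3,4-O-isopropylidenecyclohexane-1,3,4,5-tetrol in the quinic acid configuration (the carboxyl-reduced form of quinic acid 3,4-acetonide)
Conditions: 30% aq. H2O2, KF, KHCO3, THF/MeOH (1:1), rt; Na2S2O3 quench
Reagents that add atoms: hydrogen peroxide, OO
Why: Tamao oxidation: peroxide adds to the fluoride-activated alkoxysilane, C7 migrates from silicon to oxygen and the Si–O bonds are hydrolysed, releasing C7–OH and O5–H; β-hydroxy(alkoxy)silanes are oxidised under these conditions without Peterson elimination.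

Step 12
Reactants: 18 1-(hydroxymethyl)-3,4-O-isopropylidenecyclohexane-1,3,4,5-tetrol in the quinic acid configuration
Product: 20 3,4-O-isopropylidene-1,5-quinide (quinic acid 1,5-lactone 3,4-acetonide), via bridged lactol 19 (not isolated)
Conditions: TEMPO (0.2 equiv), PhI(OAc)2 (2.5 equiv), CH2Cl2, rt
Reagents that add atoms: none
Why: Nitroxyl-catalysed oxidation of the primary alcohol gives the hydroxy aldehyde, which closes with the cis O5 to lactol 19 and is oxidised on to the γ-lactone (oxidative lactonisation of a diol); only the C1 epimer with C7 cis to O5 can lactonise, so the step also checks step 10.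

Step 13
Reactants: 20 3,4-O-isopropylidene-1,5-quinide
Product: 21 1,5-quinide (quinic acid 1,5-lactone; O3 equatorial and O4 axial)
Conditions: TFA/H2O (9:1), 0 °C → rt; evaporate, toluene azeotrope
Reagents that add atoms: none
Why: Acid-catalysed acetonide hydrolysis at low water content; the bridged γ-lactone should persist, and any hydroxy acid formed should reclose on azeotropic drying.

Step 14
Reactants: 22 (E)-3,4-diacetoxycinnamic acid
Product: 23 (E)-3,4-diacetoxycinnamoyl chloride
Conditions: (COCl)2, DMF (cat.), CH2Cl2, 0 °C → rt; evaporate
Reagents that add atoms: oxalyl chloride, O=C(Cl)C(=O)Cl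
Why: Acid chloride formation through the Vilsmeier-type chloroiminium catalyst; the aryl acetates and the E-alkene are not affected.

Step 15
Reactants: 21 1,5-quinide; 23 (E)-3,4-diacetoxycinnamoyl chloride
Product: 24 3-O-(3,4-di-O-acetylcaffeoyl)-1,5-quinide
Conditions: 23 (1.0 equiv), pyridine/CH2Cl2 (1:1), −30 → 0 °C
Reagents that add atoms: none
Why: Acylation by an acid chloride in pyridine under kinetic control; O3 is the equatorial, unhindered hydroxyl, O4 is axial beside the lactone bridge and O1 is tertiary, so the first acyl group should go to O3.

Step 16
Reactants: 25 (E)-4-acetoxycinnamic acid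
Product: 26 (E)-4-acetoxycinnamoyl chloride
Conditions: (COCl)2, DMF (cat.), CH2Cl2, 0 °C → rt; evaporate
Reagents that add atoms: oxalyl chloride, O=C(Cl)C(=O)Cl
Why: Acid chloride formation as in step 14.

Step 17
Reactants: 24 3-O-(3,4-di-O-acetylcaffeoyl)-1,5-quinide; 26 (E)-4-acetoxycinnamoyl chloride
Product: 27 3-O-(3,4-di-O-acetylcaffeoyl)-4-O-(4-O-acetyl-p-coumaroyl)-1,5-quinide
Conditions: 26 (1.5 equiv), pyridine, DMAP (cat.), CH2Cl2, 0 °C → rt
Reagents that add atoms: none
Why: DMAP-catalysed acylation of the remaining secondary hydroxyl O4; the tertiary O1 should react much more slowly, and an ester on the equatorial O3 has no thermodynamic drive to move to the axial O4.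

Step 18
Reactants: 27 3-O-(3,4-di-O-acetylcaffeoyl)-4-O-(4-O-acetyl-p-coumaroyl)-1,5-quinide
Product: 28 3-O-caffeoyl-4-O-p-coumaroylquinic acid (target)
Conditions: 2 M aq. HCl/THF (1:3), rt, under argon
Reagents that add atoms: water, O
Why: Acid-catalysed hydrolysis opens the strained bridged γ-lactone (water adds at C7) and cleaves the three aryl acetates, which are more labile than the hindered secondary cinnamates; acid is used because acyl shift to the freed O5 is base-promoted, and no stereocentre is touched.

## Compound list

1 | D-arabinose | O=C[C@@H](O)[C@H](O)[C@H](O)CO | starting material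
2 | benzyl β-D-arabinopyranoside | c1ccccc1CO[C@@H]2OC[C@@H](O)[C@@H](O)[C@@H]2O | intermediate
3 | benzyl 3,4-O-isopropylidene-β-D-arabinopyranoside | c1ccccc1CO[C@@H]2OC[C@H]3OC(C)(C)O[C@H]3[C@@H]2O | intermediate
4 | benzyl 2-O-(tert-butyldimethylsilyl)-3,4-O-isopropylidene-β-D-arabinopyranoside | c1ccccc1CO[C@@H]2OC[C@H]3OC(C)(C)O[C@H]3[C@@H]2O[Si](C)(C)C(C)(C)C | intermediate
5 | 2-O-(tert-butyldimethylsilyl)-3,4-O-isopropylidene-D-arabinopyranose (lactol, anomeric mixture; not isolated) | OC1OC[C@H]2OC(C)(C)O[C@H]2[C@@H]1O[Si](C)(C)C(C)(C)C | intermediate
6 | 2-O-(tert-butyldimethylsilyl)-3,4-O-isopropylidene-D-arabinitol | OC[C@@H](O[Si](C)(C)C(C)(C)C)[C@@H]1OC(C)(C)O[C@@H]1CO | intermediate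
7 | 2-O-(tert-butyldimethylsilyl)-3,4-O-isopropylidene-1,5-bis-O-(trifluoromethylsulfonyl)-D-arabinitol | FC(F)(F)S(=O)(=O)OC[C@@H](O[Si](C)(C)C(C)(C)C)[C@@H]1OC(C)(C)O[C@@H]1COS(=O)(=O)C(F)(F)F | intermediate
8 | 1,3-dithiane | C1CSCSC1 | starting material
9 | 2-lithio-1,3-dithiane (not isolated) | [Li]C1SCCCS1 | intermediate
10 | 5-deoxy-5-(1,3-dithian-2-yl)-2-O-(tert-butyldimethylsilyl)-3,4-O-isopropylidene-1-O-(trifluoromethylsulfonyl)-D-arabinitol (monoalkylated triflate; not isolated) | FC(F)(F)S(=O)(=O)OC[C@@H](O[Si](C)(C)C(C)(C)C)[C@@H]1OC(C)(C)O[C@@H]1CC1SCCCS1 | intermediate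
11 | 5-O-(tert-butyldimethylsilyl)-3,4-O-isopropylidene-3,4,5-trihydroxycyclohexanone propane-1,3-diyl dithioketal (O3 and O4 cis, O5 trans to O4; ring configuration as in 13) | CC1(C)O[C@H]2[C@H](O[Si](C)(C)C(C)(C)C)CC3(SCCCS3)C[C@H]2O1 | intermediate
12 | 5-O-(tert-butyldimethylsilyl)-3,4-O-isopropylidene-3,4,5-trihydroxycyclohexanone (5-O-silyl ether of 13) | CC1(C)O[C@H]2[C@H](O[Si](C)(C)C(C)(C)C)CC(=O)C[C@H]2O1 | intermediate
13 | (3R,4S,5R)-5-hydroxy-3,4-(isopropylidenedioxy)cyclohexanone | CC1(C)O[C@H]2[C@H](O)CC(=O)C[C@H]2O1 | intermediate
14 | (bromomethyl)chlorodimethylsilane | C[Si](C)(Cl)CBr | starting material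
15 | 5-O-[(bromomethyl)dimethylsilyl]-3,4-O-isopropylidene-3,4,5-trihydroxycyclohexanone (5-O-silyl ether of 13) | CC1(C)O[C@H]2[C@H](O[Si](C)(C)CBr)CC(=O)C[C@H]2O1 | intermediate
16 | alkylsamarium diiodide from 15 (C–Br replaced by C–SmI2; not isolated) | CC1(C)O[C@H]2[C@H](O[Si](C)(C)C[Sm](I)I)CC(=O)C[C@H]2O1 | intermediate
17 | 7,8-O-isopropylidene-3,3-dimethyl-2-oxa-3-silabicyclo[3.3.1]nonane-5,7,8-triol (quinic numbering: O5–SiMe2–C7H2 bridge from C5 to C1, free O1–H on the O3/O4 face) | CC1(C)O[C@H]2[C@H]3C[C@](O)(C[Si](C)(C)O3)C[C@H]2O1 | intermediate
18 | 1-(hydroxymethyl)-3,4-O-isopropylidenecyclohexane-1,3,4,5-tetrol (quinic configuration) | CC1(C)O[C@H]2[C@H](O)C[C@](O)(CO)C[C@H]2O1 | intermediate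
19 | bridged lactol of 18 (7-hydroxy analogue of 20; not isolated) | CC1(C)O[C@H]2[C@H]3C[C@](O)(C(O)O3)C[C@H]2O1 | intermediate
20 | 3,4-O-isopropylidene-1,5-quinide | CC1(C)O[C@H]2[C@H]3C[C@](O)(C(=O)O3)C[C@H]2O1 | intermediate
21 | 1,5-quinide | O[C@H]1[C@H]2C[C@](O)(C(=O)O2)C[C@H]1O | intermediate
22 | (E)-3,4-diacetoxycinnamic acid | CC(=O)Oc1ccc(/C=C/C(=O)O)cc1OC(C)=O | starting material
23 | (E)-3,4-diacetoxycinnamoyl chloride | CC(=O)Oc1ccc(/C=C/C(=O)Cl)cc1OC(C)=O | intermediate
24 | 3-O-(3,4-di-O-acetylcaffeoyl)-1,5-quinide | O[C@H]1[C@H]2C[C@](O)(C(=O)O2)C[C@H]1OC(=O)/C=C/c1ccc(OC(C)=O)c(OC(C)=O)c1 | intermediate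
25 | (E)-4-acetoxycinnamic acid | CC(=O)Oc1ccc(/C=C/C(=O)O)cc1 | starting material
26 | (E)-4-acetoxycinnamoyl chloride | CC(=O)Oc1ccc(/C=C/C(=O)Cl)cc1 | intermediate
27 | 3-O-(3,4-di-O-acetylcaffeoyl)-4-O-(4-O-acetyl-p-coumaroyl)-1,5-quinide | O=C(/C=C/c1ccc(OC(C)=O)cc1)O[C@H]1[C@H]2C[C@](O)(C(=O)O2)C[C@H]1OC(=O)/C=C/c1ccc(OC(C)=O)c(OC(C)=O)c1 | intermediate
28 | 3-O-caffeoyl-4-O-p-coumaroylquinic acid | O=C(/C=C/c1ccc(O)cc1)O[C@H]1[C@H](O)C[C@](O)(C(=O)O)C[C@H]1OC(=O)/C=C/c1ccc(O)c(O)c1 | target

## Step count and least certain steps

Total: 18 steps. Longest linear sequence: 16 steps (steps 1–13, 15, 17 and 18); steps 14 and 16 are one-step side branches.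

Step 10 (key step, proposed new method). The likely failures are reduction without C–C bond formation (protonation of the carbanion, or reduction or pinacol coupling of the ketone) and enolisation by the organometallic followed by β-elimination of O5 or O3. The fallback uses known chemistry, sets out from ketone 12 and returns at triol 18. The Grignard reagent (isopropoxydimethylsilyl)methylmagnesium chloride, precomplexed with CeCl3 to suppress enolisation, is added to 12 at −78 °C. In the chair of 12 with O5 and O4 equatorial the axial O3 shields the axial approach, so equatorial attack should place the new carbon cis to O5 and give the β-hydroxysilane F1. Tamao oxidation of F1 (H2O2, KF, KHCO3) gives the 5-O-silyl diol F2, and HF·pyridine frees O5 of F2 to give 18. C1 is then under substrate control only; the lactonisation of step 12, open to the correct epimer alone, would sort the isomers.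

Step 6. After the first alkylation the base meant for C2 of 10 may attack or eliminate the remaining triflate, a second molecule of 9 may alkylate it to an open-chain bis-dithiane, or the O2 silyl ether may close onto the C5 triflate before carbon does. The fallback sets out from diol 6 and returns at ketone 12, replacing lithiated dithiane by a one-carbon unit that is alkylated twice under mild base. Diol 6 is converted with I2, PPh3 and imidazole into the stable diiodide F3. Tosylmethyl isocyanide and NaH in DMSO/Et2O (van Leusen cycloalkylation) give the 1-isocyano-1-tosylcyclohexane F4 (C1 epimers immaterial). Brief treatment with dilute aqueous HCl in THF at 0 °C hydrolyses F4 to 12. No alkyllithium is used and step 7 falls away.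

Step 12. Oxidative cleavage of the C1–C7 glycol or of the α-hydroxy aldehyde may outrun lactol closure, with loss of C7 and return to ketone 13. The fallback sets out from 18 and returns at 20 in two separate operations. Nitroxyl-catalysed oxidation with NaClO2 as stoichiometric oxidant and catalytic NaOCl in buffered MeCN/water, where chlorite takes the aldehyde to the acid at once, gives 3,4-O-isopropylidenequinic acid F5. Catalytic p-TsOH in toluene with azeotropic removal of water then closes the lactone of F5 to 20.

Step 15 (and with it step 17). Discrimination between O3 and O4 may be insufficient in the first acylation, or the first ester may migrate across the cis-diol during the second; either scrambles the positions of the two cinnamoyl groups. The fallback sets out from 21 and returns at 27, fixing the order with a silyl group. TBSCl/imidazole silylates the equatorial O3 to give 3-O-(tert-butyldimethylsilyl)-1,5-quinide F6. Chloride 26 with pyridine/DMAP acylates O4 of F6 to give the 3-O-silyl 4-O-coumaroyl quinide F7. HF·pyridine removes the silyl group under acidic conditions that should not move the ester, giving 4-O-(4-O-acetyl-p-coumaroyl)-1,5-quinide F8. Chloride 23 in pyridine at low temperature then acylates O3 of F8 to give 27.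

Step 18. During the long exposure to aqueous acid the aryl acetates may be cleaved incompletely, a cinnamate may be hydrolysed, or the coumaroyl group may shift from O4 to O5 once the lactone has opened. The fallback sets out from 27 and returns at 28 in two stages. Ammonium acetate in aqueous methanol at room temperature removes the three phenolic acetates chemoselectively and gives 3-O-caffeoyl-4-O-p-coumaroyl-1,5-quinide F9. The lactone of F9 alone is then opened with dilute aqueous HCl in THF, a much shorter acid exposure, to give 28.

## Further compounds

F1 | step 10 | 5-O-(tert-butyldimethylsilyl)-1-C-[(isopropoxydimethylsilyl)methyl]-3,4-O-isopropylidenecyclohexane-1,3,4,5-tetrol (new carbon cis to O5) | CC1(C)O[C@H]2[C@H](O[Si](C)(C)C(C)(C)C)C[C@](O)(C[Si](C)(C)OC(C)C)C[C@H]2O1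
F2 | step 10 | 5-O-(tert-butyldimethylsilyl) ether of triol 18 | CC1(C)O[C@H]2[C@H](O[Si](C)(C)C(C)(C)C)C[C@](O)(CO)C[C@H]2O1
F3 | step 6 | 1,5-dideoxy-1,5-diiodo-2-O-(tert-butyldimethylsilyl)-3,4-O-isopropylidene-D-arabinitol | IC[C@@H](O[Si](C)(C)C(C)(C)C)[C@@H]1OC(C)(C)O[C@@H]1CI
F4 | step 6 | 1-isocyano-1-tosyl-5-O-(tert-butyldimethylsilyl)-3,4-O-isopropylidenecyclohexane-3,4,5-triol (either C1 epimer) | CC1(C)O[C@H]2[C@H](O[Si](C)(C)C(C)(C)C)CC([N+]#[C-])(S(=O)(=O)c3ccc(C)cc3)C[C@H]2O1
F5 | step 12 | 3,4-O-isopropylidenequinic acid | CC1(C)O[C@H]2[C@H](O)C[C@](O)(C(=O)O)C[C@H]2O1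
F6 | step 15 | 3-O-(tert-butyldimethylsilyl)-1,5-quinide | O[C@H]1[C@H]2C[C@](O)(C(=O)O2)C[C@H]1O[Si](C)(C)C(C)(C)C
F7 | step 15 | 4-O-(4-O-acetyl-p-coumaroyl)-3-O-(tert-butyldimethylsilyl)-1,5-quinide | O=C(/C=C/c1ccc(OC(C)=O)cc1)O[C@H]1[C@H]2C[C@](O)(C(=O)O2)C[C@H]1O[Si](C)(C)C(C)(C)C
F8 | step 15 | 4-O-(4-O-acetyl-p-coumaroyl)-1,5-quinide | O=C(/C=C/c1ccc(OC(C)=O)cc1)O[C@H]1[C@H]2C[C@](O)(C(=O)O2)C[C@H]1O
F9 | step 18 | 3-O-caffeoyl-4-O-p-coumaroyl-1,5-quinide | O=C(/C=C/c1ccc(O)cc1)O[C@H]1[C@H]2C[C@](O)(C(=O)O2)C[C@H]1OC(=O)/C=C/c1ccc(O)c(O)c1
A1 | alternative 1 | 4-O-[4-(allyloxy)cinnamoyl]-3-dehydroquinic acid 1,7-isopropylidene dioxolanone | O=C(/C=C/c1ccc(OCC=C)cc1)O[C@H]1[C@H](O)C[C@@]2(OC(C)(C)OC2=O)CC1=O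
A2 | alternative 1 | acyclic keto aldehyde: citrate-derived dioxolanone with a formylmethyl arm and a 3-[4-(allyloxy)cinnamoyloxy]-2-oxopropyl arm | O=CC[C@@]1(OC(C)(C)OC1=O)CC(=O)COC(=O)/C=C/c1ccc(OCC=C)cc1
A3 | alternative 2 | 2-(trimethylsilyl)ethyl 4-deoxy-4-iodo-4-epi-1,3-O-(di-tert-butylsilylene)-5-O-(4-methoxybenzyl)quinate | I[C@@H]1[C@H](OCc2ccc(OC)cc2)C[C@]3(C(=O)OCC[Si](C)(C)C)C[C@H]1O[Si](C(C)(C)C)(C(C)(C)C)O3
A4 | alternative 2 | 2-(trimethylsilyl)ethyl 1-O-(di-tert-butylhydroxysilyl)-5-O-(4-methoxybenzyl)-3,4-dideoxyquin-3-enate (cyclohex-3-ene silanol) | C1=C[C@H](OCc2ccc(OC)cc2)C[C@](O[Si](O)(C(C)(C)C)C(C)(C)C)(C(=O)OCC[Si](C)(C)C)C1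
A5 | alternative 3 | ethyl 4,5-O-isopropylidene-3-dehydroquinate | CC1(C)O[C@H]2[C@H](O1)C[C@](O)(C(=O)OCC)CC2=O
A6 | alternative 3 | ethyl 3-[(4R,5S)-5-acetyl-2,2-dimethyl-1,3-dioxolan-4-yl]-2-oxopropanoate (acyclic diketo ester) | CC(=O)[C@H]1OC(C)(C)O[C@@H]1CC(=O)C(=O)OCC
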